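**Retrosynthetic overview**
- The target is unmasked from its tris-TBS ether by one fluoride desilylation. The tris-TBS ether is cut at the bond between the benzylic CH2 and C5 of the furanone into a 4-silyloxy-3-prenylbenzyl acetate and a 2,3-bis(silyloxy)-4-arylfuran.
- Enabling feature: the oxygen para to the benzylic CH2 on the prenylated benzene ring lets that carbon be ionised to an O-silylated para-quinone methide. C5-H of the furanone ring is γ to the lactone C=O through C3=C4, so the ring can be worn as an aromatic 2-silyloxyfuran that is nucleophilic at C5.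
- Ring order: both benzene rings are bought. The five-membered oxygen ring is made first by an arylpyruvate/formaldehyde aldol-lactonisation, then aromatised to the furan by silylation, and returned to the butenolide in the key step, which also sets C5.
- Benzyl fragment: 4-hydroxybenzaldehyde by ortho-C-prenylation, silylation, reduction and acetylation.

Key step: step 7

Remark: the sense of induction of the key step cannot be assigned in advance. The catalyst antipode that leads to (5R) is to be fixed by the first experiment (both antipodes derive from (R)- or (S)-BINOL), and all structures after it assume that antipode.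

Step 1
Reactants: 1 4-hydroxybenzaldehyde; 2 prenyl bromide (1-bromo-3-methylbut-2-ene)
Product: 3 4-hydroxy-3-(3-methylbut-2-en-1-yl)benzaldehyde
Conditions: 10% aq. KOH (1 equiv), 2 (1.1 equiv), rt
Reagents that add atoms: none
Why: In water the phenoxide oxygen is tied up by hydrogen bonding, so the ambident anion is alkylated by the allylic bromide at the free ortho carbon (phenoxide ortho-C-allylation, para position blocked by CHO), with the O-prenyl ether as a separable by-product.

Step 2
Reactants: 3 4-hydroxy-3-(3-methylbut-2-en-1-yl)benzaldehyde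
Product: 4 4-[(tert-butyldimethylsilyl)oxy]-3-(3-methylbut-2-en-1-yl)benzaldehyde
Conditions: TBSCl, imidazole, DMF, rt
Reagents that add atoms: tert-butyldimethylsilyl chloride, CC(C)(C)[Si](C)(C)Cl
Why: Imidazole-mediated O-silylation of a phenol; TBS is chosen because it is inert to silylium catalysis and all silyl groups of the route fall together at the end.

Step 3
Reactants: 4 4-[(tert-butyldimethylsilyl)oxy]-3-(3-methylbut-2-en-1-yl)benzaldehyde
Product: 5 {4-[(tert-butyldimethylsilyl)oxy]-3-(3-methylbut-2-en-1-yl)phenyl}methanol
Conditions: NaBH4, MeOH/THF, 0 °C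
Reagents that add atoms: none
Why: Chemoselective borohydride reduction of the aldehyde, which leaves the aryl silyl ether and the trisubstituted alkene untouched at 0 °C.

Step 4
Reactants: 5 {4-[(tert-butyldimethylsilyl)oxy]-3-(3-methylbut-2-en-1-yl)phenyl}methanol
Product: 6 4-[(tert-butyldimethylsilyl)oxy]-3-(3-methylbut-2-en-1-yl)benzyl acetate
Conditions: Ac2O, Et3N, DMAP (cat.), CH2Cl2, 0 °C
Reagents that add atoms: acetic anhydride, CC(=O)OC(C)=O
Why: DMAP-catalysed acylation of a primary alcohol installs the leaving group that the silylium catalyst of the key step can abstract.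

Step 5
Reactants: 7 4-hydroxyphenylpyruvic acid [3-(4-hydroxyphenyl)-2-oxopropanoic acid]; 8 formaldehyde (37% aqueous)
Product: 10 3-hydroxy-4-(4-hydroxyphenyl)furan-2(5H)-one, via aldol adduct 4-hydroxy-3-(4-hydroxyphenyl)-2-oxobutanoic acid 9 (not isolated)
Conditions: 8 (1.05 equiv), K2CO3, H2O, 0 °C → rt; then conc. HCl to pH 1, rt
Reagents that add atoms: none
Why: Aldol addition of the arylpyruvate enolate (benzylic carbon) to formaldehyde, then acid lactonisation of the γ-hydroxy acid and enolisation into conjugation with the aryl ring, the classical arylpyruvic acid/formaldehyde route to 4-aryl-3-hydroxy-2(5H)-furanones.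

Step 6
Reactants: 10 3-hydroxy-4-(4-hydroxyphenyl)furan-2(5H)-one
Product: 12 2,3-bis[(tert-butyldimethylsilyl)oxy]-4-{4-[(tert-butyldimethylsilyl)oxy]phenyl}furan, via bis-silyl butenolide 11 (not isolated)
Conditions: TBSOTf (3.3 equiv), Et3N (4 equiv), CH2Cl2, 0 °C → rt; evaporation, pentane extraction and filtration under Ar (salt-free), used at once
Reagents that add atoms: tert-butyldimethylsilyl triflate, CC(C)(C)[Si](C)(C)OS(=O)(=O)C(F)(F)F
Why: Silyl triflate/amine soft enolisation: the enol and phenol are O-silylated first, then γ-deprotonation at C5 of the silyl-activated lactone gives the aromatic 2-silyloxyfuran (standard preparation of 2-silyloxyfurans from 2(5H)-furanones).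

Step 7
Reactants: 12 2,3-bis[(tert-butyldimethylsilyl)oxy]-4-{4-[(tert-butyldimethylsilyl)oxy]phenyl}furan; 6 4-[(tert-butyldimethylsilyl)oxy]-3-(3-methylbut-2-en-1-yl)benzyl acetate
Product: 14 (5R)-3-[(tert-butyldimethylsilyl)oxy]-5-{4-[(tert-butyldimethylsilyl)oxy]-3-(3-methylbut-2-en-1-yl)benzyl}-4-{4-[(tert-butyldimethylsilyl)oxy]phenyl}furan-2(5H)-one, via O-silyl para-quinone methide cation 13 (not isolated)
Conditions: chiral imidodiphosphorimidate (IDPi) Brønsted acid (3 mol%, antipode per remark), 12 (1.2 equiv), toluene, −78 → −40 °C, 6 added slowly; Et3N quench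
Reagents that add atoms: none
Why: Proposed new method: the silylated imidodiphosphorimidate (formed from the acid and a trace of 12) silylates the acetate carbonyl of 6 and ionises it to the O-silylated para-quinone methide cation 13, held as a contact ion pair inside the confined chiral anion, and C5 of the 2-silyloxyfuran 12 adds to its exocyclic CH2 (vinylogous Mukaiyama-Michael, i.e. 1,6-addition), after which the 2-O-silyl group returns to the anion and is passed to the next acetate (released as TBSOAc). The closest known reaction types are the silylium-based counteranion-directed additions of silyl ketene acetals to CH2-type cations paired with this class of anion (aminomethylation to β2-amino acids, where the only new stereocentre likewise lies on the nucleophile), the catalytic asymmetric vinylogous Mukaiyama reactions of 2-silyloxyfurans, the silver- or Lewis-acid-promoted C5 benzylation of 2-silyloxyfurans, and 1,6-additions to para-quinone methides. No ring is closed: the aromatic furan is returned to the butenolide with the enol ether already at C3, and the quinoid cation is returned to the arene. The C5 stereocentre is set by catalyst control, the chiral anion shielding one face of the furan as it meets the achiral cation; the substrate offers no bias, so the antipode that leads to 5R is fixed by the first experiment. The step needs C5 rather than C2/C3 attack, which is secured by C5 being the only unsubstituted furan carbon and the γ-terminus of the silyl dienolate while C2 and C3 sit under two TBS-oxy groups, and it needs the cation to meet the furan rather than an arene or the prenyl alkene, which is secured by the far higher π-nucleophilicity of the silyloxyfuran and by slow addition of 6.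

Step 8
Reactants: 14 (5R)-3-[(tert-butyldimethylsilyl)oxy]-5-{4-[(tert-butyldimethylsilyl)oxy]-3-(3-methylbut-2-en-1-yl)benzyl}-4-{4-[(tert-butyldimethylsilyl)oxy]phenyl}furan-2(5H)-one
Product: 15 (5R)-3-hydroxy-5-[4-hydroxy-3-(3-methylbut-2-en-1-yl)benzyl]-4-(4-hydroxyphenyl)furan-2(5H)-one
Conditions: TBAF (3.5 equiv), AcOH (4 equiv), THF, 0 °C → rt
Reagents that add atoms: none
Why: Fluoride desilylation of two aryl silyl ethers and one enol silyl ether; the acetic acid buffer keeps the medium too weakly basic to deprotonate C5 (no epimerisation) and too weakly acidic to cyclise the ortho-prenylphenol to a chroman.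

**Compound list**
1 | 4-hydroxybenzaldehyde | O=Cc1ccc(O)cc1 | starting material
2 | prenyl bromide (1-bromo-3-methylbut-2-ene) | CC(C)=CCBr | starting material
3 | 4-hydroxy-3-(3-methylbut-2-en-1-yl)benzaldehyde | CC(C)=CCc1cc(C=O)ccc1O | intermediate
4 | 4-[(tert-butyldimethylsilyl)oxy]-3-(3-methylbut-2-en-1-yl)benzaldehyde | CC(C)=CCc1cc(C=O)ccc1O[Si](C)(C)C(C)(C)C | intermediate
5 | {4-[(tert-butyldimethylsilyl)oxy]-3-(3-methylbut-2-en-1-yl)phenyl}methanol | CC(C)=CCc1cc(CO)ccc1O[Si](C)(C)C(C)(C)C | intermediate
6 | 4-[(tert-butyldimethylsilyl)oxy]-3-(3-methylbut-2-en-1-yl)benzyl acetate | CC(C)=CCc1cc(COC(C)=O)ccc1O[Si](C)(C)C(C)(C)C | intermediate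
7 | 4-hydroxyphenylpyruvic acid | O=C(O)C(=O)Cc1ccc(O)cc1 | starting material
8 | formaldehyde (37% aqueous) | C=O | starting material
9 | 4-hydroxy-3-(4-hydroxyphenyl)-2-oxobutanoic acid (racemic aldol adduct, not isolated) | O=C(O)C(=O)C(CO)c1ccc(O)cc1 | intermediate
10 | 3-hydroxy-4-(4-hydroxyphenyl)furan-2(5H)-one | O=C1OCC(c2ccc(O)cc2)=C1O | intermediate
11 | 3-[(tert-butyldimethylsilyl)oxy]-4-{4-[(tert-butyldimethylsilyl)oxy]phenyl}furan-2(5H)-one (not isolated) | O=C1OCC(c2ccc(O[Si](C)(C)C(C)(C)C)cc2)=C1O[Si](C)(C)C(C)(C)C | intermediate
12 | 2,3-bis[(tert-butyldimethylsilyl)oxy]-4-{4-[(tert-butyldimethylsilyl)oxy]phenyl}furan | CC(C)(C)[Si](C)(C)Oc1occ(-c2ccc(O[Si](C)(C)C(C)(C)C)cc2)c1O[Si](C)(C)C(C)(C)C | intermediate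
13 | O-(tert-butyldimethylsilyl) 4-methylene-2-(3-methylbut-2-en-1-yl)cyclohexa-2,5-dien-1-one oxocarbenium ion (the 4-silyloxybenzyl cation, as its ion pair with the chiral anion; not isolated) | C=C1C=CC(=[O+][Si](C)(C)C(C)(C)C)C(CC=C(C)C)=C1 | intermediate
14 | (5R)-3-[(tert-butyldimethylsilyl)oxy]-5-{4-[(tert-butyldimethylsilyl)oxy]-3-(3-methylbut-2-en-1-yl)benzyl}-4-{4-[(tert-butyldimethylsilyl)oxy]phenyl}furan-2(5H)-one | CC(C)=CCc1cc(C[C@H]2OC(=O)C(O[Si](C)(C)C(C)(C)C)=C2c2ccc(O[Si](C)(C)C(C)(C)C)cc2)ccc1O[Si](C)(C)C(C)(C)C | intermediate
15 | (5R)-3-hydroxy-5-[4-hydroxy-3-(3-methylbut-2-en-1-yl)benzyl]-4-(4-hydroxyphenyl)furan-2(5H)-one | CC(C)=CCc1cc(C[C@H]2OC(=O)C(O)=C2c2ccc(O)cc2)ccc1O | target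

**Step count**
Total steps: 8. Longest linear sequence: 6 (steps 1, 2, 3, 4, 7, 8); the furan branch (steps 5, 6) joins at step 7.

**Steps most likely to fail**

Step 7 (Proposed new method). The chiral anion may discriminate the two faces of the furan poorly when the electrophile is a bare CH2 cation. The cation may also be consumed by Friedel-Crafts self-condensation or by attack at C2/C3 of the furan, and ionisation of the primary acetate may be slow at low temperature. The fallback uses known chemistry and sets out from 12 and 4. A catalytic asymmetric vinylogous Mukaiyama aldol addition of 12 to aldehyde 4 (chiral Ti(IV)-BINOL-type Lewis acid, CH2Cl2 or Et2O, −20 °C, anti-selective for 2-silyloxyfurans and aromatic aldehydes) should give the O-silyl aldol adduct F1. In F1, C5 has the spatial arrangement of 14; it is formally 5S only because the CIP priorities change. Both high diastereoselectivity and high enantioselectivity are needed, because syn and anti adducts from the same aldehyde face differ at C5. Ionic deoxygenation of the para-silyloxybenzylic silyl ether of F1 (Et3SiH, cat. TMSOTf, CH2Cl2, −78 °C; the same para-oxygen-stabilised cation, now trapped by hydride) removes the carbinol centre and comes back to the route at 14.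

Step 1. O-alkylation and double prenylation may outrun ortho-C-alkylation and leave little of the desired phenol. The fallback sets out from 1. Ortho-bromination (NBS, MeCN, 0 °C) gives 3-bromo-4-hydroxybenzaldehyde F2. Silylation (TBSCl, imidazole, DMF) gives 3-bromo-4-[(tert-butyldimethylsilyl)oxy]benzaldehyde F3. A Stille coupling with tributyl(3-methylbut-2-en-1-yl)stannane (Pd(PPh3)4, toluene, 100 °C) then delivers the linear prenyl arene and comes back to the route at 4, bypassing 3.

Step 6. The electron-rich bis(silyloxy)furan may be lost by hydrolysis or oxidation during salt removal, γ-enolisation may stay incomplete, and carried-over triflate salts would open an achiral background path in step 7. The fallback sets out from 10. TBSCl (2.2 equiv)/imidazole in DMF gives the bench-stable butenolide 11, which is purified by chromatography. TIPSOTf/Et3N (CH2Cl2, 0 °C) then converts 11 into the sturdier 2-triisopropylsilyloxy furan F4, which can be chromatographed on Et3N-deactivated silica. F4 takes the place of 12 in step 7 and comes back to the route at 14, the 2-O-silyl group leaving as its acetate.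

**Further compounds**
F1 | step 7 | 3-[(tert-butyldimethylsilyl)oxy]-5-{[(tert-butyldimethylsilyl)oxy][4-[(tert-butyldimethylsilyl)oxy]-3-(3-methylbut-2-en-1-yl)phenyl]methyl}-4-{4-[(tert-butyldimethylsilyl)oxy]phenyl}furan-2(5H)-one, C5 as in 14 (formally 5S), anti carbinol epimer expected and left undefined in the SMILES | CC(C)=CCc1cc(C(O[Si](C)(C)C(C)(C)C)[C@H]2OC(=O)C(O[Si](C)(C)C(C)(C)C)=C2c2ccc(O[Si](C)(C)C(C)(C)C)cc2)ccc1O[Si](C)(C)C(C)(C)C
F2 | step 1 | 3-bromo-4-hydroxybenzaldehyde | O=Cc1ccc(O)c(Br)c1
F3 | step 1 | 3-bromo-4-[(tert-butyldimethylsilyl)oxy]benzaldehyde | O=Cc1ccc(O[Si](C)(C)C(C)(C)C)c(Br)c1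
F4 | step 6 | 3-[(tert-butyldimethylsilyl)oxy]-4-{4-[(tert-butyldimethylsilyl)oxy]phenyl}-2-[(triisopropylsilyl)oxy]furan | CC(C)[Si](Oc1occ(-c2ccc(O[Si](C)(C)C(C)(C)C)cc2)c1O[Si](C)(C)C(C)(C)C)(C(C)C)C(C)C
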